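**Plan**

- The cyclohexene is numbered C1 (carbinol carbon bearing CH2OAc), C2 (OAc), C3=C4, C5 and C6 (benzoates). The retrosynthesis cuts C1–C2 and C4–C5 together: C2–C3=C4 is a malondialdehyde unit, and C5–C6–C1 with the CH2O carbon is a tetronic acid.
- Enabling feature: the CH2O carbon on C1 and the oxygen on C5 are cis-1,3 across C6, so they can be one γ-lactone. With C6 as a ketone, C1 and C5 become C3 and C5 of an aromatic 2,4-dioxyfuran, its two nucleophilic carbons.
- Forward: tetronic acid → 3-benzyloxy derivative → 2,4-bis(silyloxy)furan. A TiCl4-mediated dearomatizing [3+3] union with 3-methoxyacrolein forms C4–C5, then C1–C2, giving a 6-oxabicyclo[3.2.1]octene (furanone ring first, carbocycle second).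
- The lactone bridge, absent from the target, is cut with LiAlH4, which also reduces the C6 ketone. Acylations and deprotections finish the route.
- Stereochemistry: C1/C5 are fixed by the bridge, C2 is set in the aldol closure, C6 by hydride addition from the lactone face. Absolute configuration comes from lipase resolution of the bicyclic alcohol.

Key step: step 4

Remark: (E)-3-methoxyacrolein is taken as a purchasable reagent. Racemates are written as two SMILES joined by a dot. In the bicycles C1, C2–C4, C5, C7 and C8 are target C1, C2–C4, C5, the CH2O carbon and C6.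

**Step 1**
Reactants: 1 tetronic acid
Product: 2 3-diazofuran-2,4(3H,5H)-dione
Conditions: 4-acetamidobenzenesulfonyl azide, Et3N, MeCN, 0 °C → rt
Reagents that add atoms: 4-acetamidobenzenesulfonyl azide CC(=O)Nc1ccc(cc1)S(=O)(=O)N=[N+]=[N-]
Why: Regitz diazo transfer to the doubly activated C3 methylene of a cyclic 1,3-dicarbonyl compound.

**Step 2**
Reactants: 2 3-diazofuran-2,4(3H,5H)-dione; 3 benzyl alcohol
Product: 4 3-(benzyloxy)-4-hydroxyfuran-2(5H)-one
Conditions: Rh2(OAc)4 (cat.), benzene, 80 °C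
Reagents that add atoms: none
Why: Rhodium carbenoid O–H insertion of a cyclic 2-diazo-1,3-dicarbonyl compound into an alcohol places the benzyloxy group on C3, and the product rests as the enol.

**Step 3**
Reactants: 4 3-(benzyloxy)-4-hydroxyfuran-2(5H)-one
Product: 5 3-(benzyloxy)-2,4-bis(trimethylsilyloxy)furan
Conditions: TMSOTf (2.2 equiv), Et3N (3 equiv), Et2O, 0 °C → rt; filtered under argon and used crude
Reagents that add atoms: trimethylsilyl trifluoromethanesulfonate C[Si](C)(C)OS(=O)(=O)C(F)(F)F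
Why: O-silylation of the enol followed by γ-deprotonation and silylation of the butenolide, the usual route to 2-silyloxyfurans, gives the aromatic cyclic 1,3-bis(silyl enol ether).

**Step 4**
Reactants: 5 3-(benzyloxy)-2,4-bis(trimethylsilyloxy)furan; 6 (E)-3-methoxyprop-2-enal
Product: 8 racemic (1R*,2S*,5R*)-1-(benzyloxy)-2-hydroxy-6-oxabicyclo[3.2.1]oct-3-ene-7,8-dione, via open-chain Z-enal 7 (not isolated)
Conditions: 6 and TiCl4 (1.5 equiv) premixed, CH2Cl2, 4 Å molecular sieves, −78 °C; then 5, −78 → −20 °C; aqueous NaHCO3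
Reagents that add atoms: none
Why: Proposed new method: TiCl4 turns 6 into a vinylogous oxocarbenium ion that is attacked by C5 of furan 5 (the unsubstituted terminus of this cyclic 1,3-bis(silyl enol ether), whereas C3 is fully substituted), and loss of methoxide gives enal 7 with the C4 enol silyl ether intact; the closest known reactions are the Chan/Langer formal [3+3] cyclizations of 1,3-bis(silyl enol ethers) with 3-alkoxy- or 3-silyloxy-enones and the vinylogous Mukaiyama reactions of 2-silyloxyfurans. The carbocycle then closes by intramolecular Mukaiyama aldol addition of C3 to the aldehyde, a 6-(enolendo)-exo-trig closure open only to the Z enal, so the E isomer has to equilibrate (reversible conjugate addition of chloride) and is drained through the Z form. C1 and C5 are fixed relative to one another by the bridge, because the three-carbon unit can span only one face of the furanone; C2 is set in the aldol step, where an antiperiplanar arrangement of C=O and the enol C=C, supported by TiCl4 chelation of the aldehyde oxygen to the C1 benzyloxy and lactone carbonyl oxygens, should put the C2 oxygen on the lactone side. The step needs C5-before-C3 attack (sterics and the normal terminal selectivity), C- over O-cyclization (O4 stays silylated until the C–C bond exists) and survival of the aldol, which the two bridgeheads secure since dehydration or aromatization would need a bridgehead double bond. The product is racemic because both partners are achiral.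

**Step 5**
Reactants: 8 racemic (1R*,2S*,5R*)-1-(benzyloxy)-2-hydroxy-6-oxabicyclo[3.2.1]oct-3-ene-7,8-dione
Product: 9 (1R,2S,5R)-1-(benzyloxy)-2-hydroxy-6-oxabicyclo[3.2.1]oct-3-ene-7,8-dione
Conditions: Burkholderia cepacia lipase (Amano PS, immobilized), vinyl acetate, MTBE, 30 °C, run to just past half conversion; chromatography
Reagents that add atoms: none
Why: Lipase-catalysed kinetic resolution of a secondary allylic alcohol; by the empirical rule (large group C1, medium group vinyl C3) the 2R enantiomer should be acetylated, leaving 9 as the unreacted alcohol under neutral conditions that do not trigger retro-aldol opening.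

**Step 6**
Reactants: 9 (1R,2S,5R)-1-(benzyloxy)-2-hydroxy-6-oxabicyclo[3.2.1]oct-3-ene-7,8-dione
Product: 10 (1R,2S,5R)-1-(benzyloxy)-2-[(tert-butyldimethylsilyl)oxy]-6-oxabicyclo[3.2.1]oct-3-ene-7,8-dione
Conditions: TBSOTf, 2,6-lutidine, CH2Cl2, −78 → 0 °C
Reagents that add atoms: tert-butyldimethylsilyl trifluoromethanesulfonate CC(C)(C)[Si](C)(C)OS(=O)(=O)C(F)(F)F
Why: Silylation with a silyl triflate and a weak hindered base caps the aldol hydroxyl without retro-aldol cleavage and marks O2 apart from the hydroxyls released next.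

**Step 7**
Reactants: 10 (1R,2S,5R)-1-(benzyloxy)-2-[(tert-butyldimethylsilyl)oxy]-6-oxabicyclo[3.2.1]oct-3-ene-7,8-dione
Product: 11 [(1S,2S,5R,6S)-1-(benzyloxy)-2-[(tert-butyldimethylsilyl)oxy]-5,6-dihydroxycyclohex-3-en-1-yl]methanol
Conditions: LiAlH4, THF, −78 °C, then 0 °C; aqueous potassium sodium tartrate
Reagents that add atoms: none
Why: Hydride reduction of ketone and lactone; hydride should reach the C8 ketone over the flat, hydrogen-free lactone bridge and not over the three-carbon bridge with its axial C2–H, which places the new hydroxyl cis to the C1 oxygen, and lactone reduction then releases CH2OH and the C5 hydroxyl.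

**Step 8**
Reactants: 11 [(1S,2S,5R,6S)-1-(benzyloxy)-2-[(tert-butyldimethylsilyl)oxy]-5,6-dihydroxycyclohex-3-en-1-yl]methanol
Product: 12 [(1S,2S,5R,6S)-1-(benzyloxy)-2-[(tert-butyldimethylsilyl)oxy]-5,6-dihydroxycyclohex-3-en-1-yl]methyl acetate
Conditions: AcCl (1.05 equiv), 2,4,6-collidine, CH2Cl2, −78 °C
Reagents that add atoms: acetyl chloride CC(=O)Cl
Why: Acetyl chloride with collidine at low temperature acylates a primary hydroxyl selectively in the presence of secondary ones.

**Step 9**
Reactants: 12 [(1S,2S,5R,6S)-1-(benzyloxy)-2-[(tert-butyldimethylsilyl)oxy]-5,6-dihydroxycyclohex-3-en-1-yl]methyl acetate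
Product: 13 [(1S,2S,5R,6S)-5,6-bis(benzoyloxy)-1-(benzyloxy)-2-[(tert-butyldimethylsilyl)oxy]cyclohex-3-en-1-yl]methyl acetate
Conditions: BzCl (3 equiv), pyridine, DMAP (cat.), CH2Cl2, 0 °C → rt
Reagents that add atoms: benzoyl chloride O=C(Cl)c1ccccc1
Why: DMAP-catalysed benzoylation of the two remaining secondary hydroxyls, which are the only free ones.

**Step 10**
Reactants: 13 [(1S,2S,5R,6S)-5,6-bis(benzoyloxy)-1-(benzyloxy)-2-[(tert-butyldimethylsilyl)oxy]cyclohex-3-en-1-yl]methyl acetate
Product: 14 [(1R,2S,5R,6S)-5,6-bis(benzoyloxy)-1-(benzyloxy)-2-hydroxycyclohex-3-en-1-yl]methyl acetate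
Conditions: HF·pyridine, THF/pyridine, 0 °C → rt
Reagents that add atoms: none
Why: Buffered fluoride desilylation leaves the esters intact, and any acetyl shift between O7 and O2 is harmless because both end as acetates.

**Step 11**
Reactants: 14 [(1R,2S,5R,6S)-5,6-bis(benzoyloxy)-1-(benzyloxy)-2-hydroxycyclohex-3-en-1-yl]methyl acetate
Product: 15 [(1R,2S,5R,6S)-2-(acetyloxy)-5,6-bis(benzoyloxy)-1-(benzyloxy)cyclohex-3-en-1-yl]methyl acetate
Conditions: Ac2O, pyridine, DMAP (cat.), CH2Cl2, rt
Reagents that add atoms: acetic anhydride CC(=O)OC(C)=O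
Why: Standard acetylation of the only free hydroxyl.

**Step 12**
Reactants: 15 [(1R,2S,5R,6S)-2-(acetyloxy)-5,6-bis(benzoyloxy)-1-(benzyloxy)cyclohex-3-en-1-yl]methyl acetate
Product: 16 [(1R,2S,5R,6S)-2-(acetyloxy)-5,6-bis(benzoyloxy)-1-hydroxycyclohex-3-en-1-yl]methyl acetate
Conditions: BCl3, pentamethylbenzene, CH2Cl2, −78 °C; MeOH quench
Reagents that add atoms: none
Why: Lewis acid debenzylation with a non-basic cation scavenger cleaves the benzyl ether at low temperature without touching esters or the alkene, and the hindered tertiary hydroxyl has no tendency to take up a neighbouring acyl group.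

**Compound list**

1 | tetronic acid (4-hydroxyfuran-2(5H)-one) | O=C1C=C(O)CO1 | starting material
2 | 3-diazofuran-2,4(3H,5H)-dione | [N-]=[N+]=C1C(=O)COC1=O | intermediate
3 | benzyl alcohol | OCc1ccccc1 | starting material
4 | 3-(benzyloxy)-4-hydroxyfuran-2(5H)-one | O=C1OCC(O)=C1OCc1ccccc1 | intermediate
5 | 3-(benzyloxy)-2,4-bis(trimethylsilyloxy)furan | C[Si](C)(C)Oc1occ(O[Si](C)(C)C)c1OCc1ccccc1 | intermediate
6 | (E)-3-methoxyprop-2-enal | CO/C=C/C=O | starting material
7 | racemic 3-(benzyloxy)-5-[(1Z)-3-oxoprop-1-en-1-yl]-4-(trimethylsilyloxy)furan-2(5H)-one | O=C/C=C\C1OC(=O)C(OCc2ccccc2)=C1O[Si](C)(C)C | intermediate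
8 | racemic (1R*,2S*,5R*)-1-(benzyloxy)-2-hydroxy-6-oxabicyclo[3.2.1]oct-3-ene-7,8-dione (2-OH on the lactone side) | O=C1O[C@@H]2C=C[C@H](O)[C@@]1(OCc1ccccc1)C2=O.O=C1O[C@H]2C=C[C@@H](O)[C@]1(OCc1ccccc1)C2=O | intermediate
9 | (1R,2S,5R)-1-(benzyloxy)-2-hydroxy-6-oxabicyclo[3.2.1]oct-3-ene-7,8-dione | O=C1O[C@@H]2C=C[C@H](O)[C@@]1(OCc1ccccc1)C2=O | intermediate
10 | (1R,2S,5R)-1-(benzyloxy)-2-[(tert-butyldimethylsilyl)oxy]-6-oxabicyclo[3.2.1]oct-3-ene-7,8-dione | O=C1O[C@@H]2C=C[C@H](O[Si](C)(C)C(C)(C)C)[C@@]1(OCc1ccccc1)C2=O | intermediate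
11 | [(1S,2S,5R,6S)-1-(benzyloxy)-2-[(tert-butyldimethylsilyl)oxy]-5,6-dihydroxycyclohex-3-en-1-yl]methanol | OC[C@@]1(OCc2ccccc2)[C@@H](O[Si](C)(C)C(C)(C)C)C=C[C@@H](O)[C@@H]1O | intermediate
12 | [(1S,2S,5R,6S)-1-(benzyloxy)-2-[(tert-butyldimethylsilyl)oxy]-5,6-dihydroxycyclohex-3-en-1-yl]methyl acetate | CC(=O)OC[C@@]1(OCc2ccccc2)[C@@H](O[Si](C)(C)C(C)(C)C)C=C[C@@H](O)[C@@H]1O | intermediate
13 | [(1S,2S,5R,6S)-5,6-bis(benzoyloxy)-1-(benzyloxy)-2-[(tert-butyldimethylsilyl)oxy]cyclohex-3-en-1-yl]methyl acetate | CC(=O)OC[C@@]1(OCc2ccccc2)[C@@H](O[Si](C)(C)C(C)(C)C)C=C[C@@H](OC(=O)c2ccccc2)[C@@H]1OC(=O)c1ccccc1 | intermediate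
14 | [(1R,2S,5R,6S)-5,6-bis(benzoyloxy)-1-(benzyloxy)-2-hydroxycyclohex-3-en-1-yl]methyl acetate | CC(=O)OC[C@@]1(OCc2ccccc2)[C@@H](O)C=C[C@@H](OC(=O)c2ccccc2)[C@@H]1OC(=O)c1ccccc1 | intermediate
15 | [(1R,2S,5R,6S)-2-(acetyloxy)-5,6-bis(benzoyloxy)-1-(benzyloxy)cyclohex-3-en-1-yl]methyl acetate | CC(=O)OC[C@@]1(OCc2ccccc2)[C@@H](OC(C)=O)C=C[C@@H](OC(=O)c2ccccc2)[C@@H]1OC(=O)c1ccccc1 | intermediate
16 | [(1R,2S,5R,6S)-2-(acetyloxy)-5,6-bis(benzoyloxy)-1-hydroxycyclohex-3-en-1-yl]methyl acetate | CC(=O)OC[C@@]1(O)[C@@H](OC(C)=O)C=C[C@@H](OC(=O)c2ccccc2)[C@@H]1OC(=O)c1ccccc1 | target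

**Totals**

Total steps: 12. Longest linear sequence: 12 steps (1 → 16).

**Steps most likely to fail**

Step 4 (proposed new method). The cascade may stop at the open-chain E enal, close through oxygen O4 to a cyclic hemiacetal after adventitious desilylation, or start at C3 of the furan. The fallback builds the two bonds separately with known reactions and lets ring closure fix the cis alkene. It sets out from 5. A BF3·OEt2-mediated vinylogous Mukaiyama aldol addition of 5 to (trimethylsilyl)acetaldehyde, followed by acid-induced Peterson elimination of the β-hydroxysilane, should give racemic 3-(benzyloxy)-4-hydroxy-5-vinylfuran-2(5H)-one F1. Allylic alkylation at C3 with prop-2-ene-1,1-diyl diacetate and Pd(PPh3)4 (zerovalent palladium, attack at the acetoxy-bearing allyl terminus as known for geminal diacetates) should give the 3-(1-acetoxyallyl) dione F2. Its C5 centre epimerizes through the enol, so ring-closing metathesis with the second-generation Grubbs catalyst can drain the cis isomer to the bicyclic acetate F3, where C2 epimers are separated. Lipase-catalysed hydrolysis in neutral NaH2PO4/Na2HPO4 buffer removes the acetate and the route is rejoined at 8.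

Step 5. The lipase may discriminate poorly between the enantiomers of a hindered alcohol next to a quaternary centre, or the aldol may open under the reaction conditions. The fallback is a classical resolution one stage later and sets out from 8. Silylation as in step 6 gives racemic silyl ether F4. NaBH4 in MeOH/CH2Cl2 at −78 °C reduces the ketone to racemic hydroxy lactone F5. LiOH in aqueous THF opens the lactone, and the carboxylic acid is resolved by crystallizing its salt with one enantiomer of 1-phenylethylamine, giving acid F6. LiAlH4 reduction of F6 returns to the route at 11.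

Step 7. Hydride may add to the C8 ketone from the wrong face, giving the C6 epimer. The fallback sets the C6 configuration by inversion instead of by hydride approach and sets out from 10. The epimeric triol F7 obtained from the same reduction is acetylated at the primary hydroxyl as in step 8 to give F8. The less hindered allylic C5 hydroxyl is then benzoylated selectively (BzCl 1.1 equiv, pyridine, −40 °C) to give F9. A Mitsunobu reaction at C6 with benzoic acid, PPh3 and diisopropyl azodicarboxylate inverts that centre while installing the second benzoate, and the route is rejoined at 13.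

**Further compounds**

F1 | step 4 | racemic 3-(benzyloxy)-4-hydroxy-5-vinylfuran-2(5H)-one | C=CC1OC(=O)C(OCc2ccccc2)=C1O
F2 | step 4 | racemic 3-[1-(acetyloxy)prop-2-en-1-yl]-3-(benzyloxy)-5-vinylfuran-2,4(3H,5H)-dione (C3 and acetoxy carbon as in 8, C5 epimerizable) | O=C1OC(C=C)C(=O)[C@]1(OCc1ccccc1)[C@@H](OC(C)=O)C=C.O=C1OC(C=C)C(=O)[C@@]1(OCc1ccccc1)[C@H](OC(C)=O)C=C
F3 | step 4 | racemic (1R*,2S*,5R*)-1-(benzyloxy)-7,8-dioxo-6-oxabicyclo[3.2.1]oct-3-en-2-yl acetate | O=C1O[C@@H]2C=C[C@H](OC(C)=O)[C@@]1(OCc1ccccc1)C2=O.O=C1O[C@H]2C=C[C@@H](OC(C)=O)[C@]1(OCc1ccccc1)C2=O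
F4 | step 5 | racemic 1-(benzyloxy)-2-[(tert-butyldimethylsilyl)oxy]-6-oxabicyclo[3.2.1]oct-3-ene-7,8-dione (racemate of 10) | O=C1O[C@@H]2C=C[C@H](O[Si](C)(C)C(C)(C)C)[C@@]1(OCc1ccccc1)C2=O.O=C1O[C@H]2C=C[C@@H](O[Si](C)(C)C(C)(C)C)[C@]1(OCc1ccccc1)C2=O
F5 | step 5 | racemic 1-(benzyloxy)-2-[(tert-butyldimethylsilyl)oxy]-8-hydroxy-6-oxabicyclo[3.2.1]oct-3-en-7-one (8-OH anti to the lactone bridge) | O=C1O[C@@H]2C=C[C@H](O[Si](C)(C)C(C)(C)C)[C@@]1(OCc1ccccc1)[C@H]2O.O=C1O[C@H]2C=C[C@@H](O[Si](C)(C)C(C)(C)C)[C@]1(OCc1ccccc1)[C@@H]2O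
F6 | step 5 | (1S,2S,5R,6S)-1-(benzyloxy)-2-[(tert-butyldimethylsilyl)oxy]-5,6-dihydroxycyclohex-3-ene-1-carboxylic acid | OC(=O)[C@@]1(OCc2ccccc2)[C@@H](O[Si](C)(C)C(C)(C)C)C=C[C@@H](O)[C@@H]1O
F7 | step 7 | [(1S,2S,5R,6R)-1-(benzyloxy)-2-[(tert-butyldimethylsilyl)oxy]-5,6-dihydroxycyclohex-3-en-1-yl]methanol (C6 epimer of 11) | OC[C@@]1(OCc2ccccc2)[C@@H](O[Si](C)(C)C(C)(C)C)C=C[C@@H](O)[C@H]1O
F8 | step 7 | [(1S,2S,5R,6R)-1-(benzyloxy)-2-[(tert-butyldimethylsilyl)oxy]-5,6-dihydroxycyclohex-3-en-1-yl]methyl acetate | CC(=O)OC[C@@]1(OCc2ccccc2)[C@@H](O[Si](C)(C)C(C)(C)C)C=C[C@@H](O)[C@H]1O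
F9 | step 7 | [(1S,2S,5R,6R)-5-(benzoyloxy)-1-(benzyloxy)-2-[(tert-butyldimethylsilyl)oxy]-6-hydroxycyclohex-3-en-1-yl]methyl acetate | CC(=O)OC[C@@]1(OCc2ccccc2)[C@@H](O[Si](C)(C)C(C)(C)C)C=C[C@@H](OC(=O)c2ccccc2)[C@H]1O
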